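**Strategy.** Numbering the chain from the benzylic carbon (C1) to C12, the route rests on one fact: C1 sits on the guaiacyl ring para to the phenol oxygen, so a C1–O bond to the C5 oxygen is a hydrogenolysable tether and C1–C5 plus that oxygen can be built as one oxane ring. A catalytic asymmetric hetero-Diels–Alder reaction forms C1–C2 and C5–O, closes this ring and sets C5 in one operation. Its precursor is the 2-triethylsilyloxy diene carrying C2–C12 (from octanal and an acetonyl ylide) paired with O-benzylvanillin. The ring then relays C5 to C3 by an axial-selective ketone reduction and is cut open.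

Key step: step 3

Catalyst: [(L)CrCl], trivalent chromium, L = dianion of (1S,2R)-1-{[3-(1-adamantyl)-2-hydroxy-5-methylbenzylidene]amino}indan-2-ol (C27H29NO2).

Assumption: the (1S,2R) complex is taken to expose the aldehyde face that leads to the 2S adduct, by analogy with the usual sense of this catalyst class; if the opposite sense is found, the (1R,2S) complex is used and nothing else changes.

**Step 1**
Reactants: 1 octanal; 2 1-(triphenylphosphoranylidene)propan-2-one
Product: 3 (E)-undec-3-en-2-one
Conditions: toluene, 90 °C
Reagents that add atoms: none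
Why: Wittig olefination with a ketone-stabilised ylide is reliably E-selective and, the ylide being only weakly basic, tolerates the enolisable aldehyde.

**Step 2**
Reactants: 3 (E)-undec-3-en-2-one
Product: 4 (E)-triethyl(undeca-1,3-dien-2-yloxy)silane
Conditions: Et3SiOTf, Et3N, Et2O, 0 °C
Reagents that add atoms: triethylsilyl trifluoromethanesulfonate, CC[Si](CC)(CC)OS(=O)(=O)C(F)(F)F
Why: Silyl enol ether formation by soft enolisation: the silyl triflate activates the carbonyl oxygen and Et3N removes a methyl proton in preference to a γ-proton, which should give the cross-conjugated 2-silyloxy diene with the E-alkene intact.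

**Step 3**
Reactants: 4 (E)-triethyl(undeca-1,3-dien-2-yloxy)silane; 5 4-(benzyloxy)-3-methoxybenzaldehyde
Product: 7 (2S,6S)-2-[4-(benzyloxy)-3-methoxyphenyl]-6-heptyltetrahydro-4H-pyran-4-one, via silyl enol ether cycloadduct 6 (not isolated)
Conditions: [(L)CrCl] (10 mol%), 4 Å molecular sieves, TBME, rt; filter; then 1 M aq. HCl, THF, 0 °C
Reagents that add atoms: none
Why: The chromium centre of [(L)CrCl] binds the aldehyde oxygen as a Lewis acid and the s-cis diene adds in a concerted, asynchronous [4+2] cycloaddition, the C–C bond from the diene CH2 terminus to the carbonyl carbon running ahead of the C–O bond; this is the known enantioselective hetero-Diels–Alder reaction of singly oxygenated 2-silyloxy dienes with aldehydes under tridentate Schiff-base CrCl catalysis. The one new ring (oxane atoms O1 and C2 to C6) is closed by the cycloaddition itself, both ring bonds arising in the same suprafacial event and not by a separate cyclisation. The benzylic stereocenter (pyran C2) is set by the catalyst, which shields one face of the bound aldehyde and is chosen in the (1S,2R) series to give 2S. The heptyl-bearing stereocenter (pyran C6, target C5) is set relative to C2 by endo approach of the (E)-diene, which places aryl and heptyl cis and so makes C6 S. Regioselectivity is secured by the 2-silyloxy group, which makes the unsubstituted diene terminus the nucleophilic carbon, and chemoselectivity by an aldehyde without α-hydrogens, so that enolisation cannot compete. Brief aqueous acid should then hydrolyse the silyl enol ether to the ketone without touching either stereocenter.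

**Step 4**
Reactants: 7 (2S,6S)-2-[4-(benzyloxy)-3-methoxyphenyl]-6-heptyltetrahydro-4H-pyran-4-one
Product: 8 (2S,4S,6S)-2-[4-(benzyloxy)-3-methoxyphenyl]-6-heptyltetrahydro-2H-pyran-4-ol
Conditions: LiBH(s-Bu)3, THF, −78 °C; then H2O
Reagents that add atoms: none
Why: Diastereoselective ketone reduction with a bulky trialkylborohydride: the chair is locked by the two equatorial substituents, hydride should arrive along the equatorial trajectory, and the new carbinol (pyran C4, target C3) then carries an axial hydroxyl trans to heptyl under substrate control.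

**Step 5**
Reactants: 8 (2S,4S,6S)-2-[4-(benzyloxy)-3-methoxyphenyl]-6-heptyltetrahydro-2H-pyran-4-ol
Product: 9 (3R,5S)-1-(4-hydroxy-3-methoxyphenyl)dodecane-3,5-diol
Conditions: H2 (3 bar), 10% Pd/C, EtOH–AcOH (10:1), rt
Reagents that add atoms: none
Why: Heterogeneous catalytic hydrogenolysis of benzylic C–O bonds: the phenol benzyl ether should cleave first and the ring C2–O bond, activated by the freed para-hydroxyl, second, which opens the oxane to the syn-diol while the two carbinol centres, neither benzylic, stay untouched.

**Step 6**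
Reactants: 9 (3R,5S)-1-(4-hydroxy-3-methoxyphenyl)dodecane-3,5-diol
Product: 11 (3R,5S)-1-(4-hydroxy-3-methoxyphenyl)dodecane-3,5-diyl diacetate, via triacetate 10 (not isolated)
Conditions: Ac2O, Et3N, DMAP (cat.), CH2Cl2, rt; then pyrrolidine, 0 °C to rt
Reagents that add atoms: acetic anhydride, CC(=O)OC(C)=O
Why: DMAP-catalysed acylation should esterify all three hydroxyls, and chemoselective aminolysis then removes only the aryl acetate, whose phenoxide is a far better leaving group than a secondary alkoxide, while the amine also destroys the excess anhydride.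

**Compound list**

1 | octanal | CCCCCCCC=O | starting material
2 | 1-(triphenylphosphoranylidene)propan-2-one | CC(=O)C=P(c1ccccc1)(c1ccccc1)c1ccccc1 | starting material
3 | (E)-undec-3-en-2-one | CCCCCCC/C=C/C(C)=O | intermediate
4 | (E)-triethyl(undeca-1,3-dien-2-yloxy)silane | C=C(O[Si](CC)(CC)CC)/C=C/CCCCCCC | intermediate
5 | 4-(benzyloxy)-3-methoxybenzaldehyde | COc1cc(C=O)ccc1OCc1ccccc1 | starting material
6 | (2S,6S)-2-[4-(benzyloxy)-3-methoxyphenyl]-6-heptyl-4-(triethylsilyloxy)-3,6-dihydro-2H-pyran (2,6-cis) | CCCCCCC[C@@H](C=C(O[Si](CC)(CC)CC)C[C@H]1c2ccc(OCc3ccccc3)c(OC)c2)O1 | intermediate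
7 | (2S,6S)-2-[4-(benzyloxy)-3-methoxyphenyl]-6-heptyltetrahydro-4H-pyran-4-one (2,6-cis) | CCCCCCC[C@@H](CC(=O)C[C@H]1c2ccc(OCc3ccccc3)c(OC)c2)O1 | intermediate
8 | (2S,4S,6S)-2-[4-(benzyloxy)-3-methoxyphenyl]-6-heptyltetrahydro-2H-pyran-4-ol (axial OH, trans to aryl and heptyl) | CCCCCCC[C@@H](C[C@H](O)C[C@H]1c2ccc(OCc3ccccc3)c(OC)c2)O1 | intermediate
9 | (3R,5S)-1-(4-hydroxy-3-methoxyphenyl)dodecane-3,5-diol (syn) | CCCCCCC[C@@H](C[C@@H](CCc1ccc(O)c(OC)c1)O)O | intermediate
10 | (3R,5S)-1-(4-acetoxy-3-methoxyphenyl)dodecane-3,5-diyl diacetate | CCCCCCC[C@@H](C[C@@H](CCc1ccc(OC(C)=O)c(OC)c1)OC(C)=O)OC(C)=O | intermediate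
11 | (3R,5S)-1-(4-hydroxy-3-methoxyphenyl)dodecane-3,5-diyl diacetate | CCCCCCC[C@@H](C[C@@H](CCc1ccc(O)c(OC)c1)OC(C)=O)OC(C)=O | target

**Step count.** Total: 6 steps. Longest linear sequence: 6 steps (octanal 1 to 11; aldehyde 5 enters at step 3).

**Steps most likely to fail**

1. Step 3. The electron-rich aryl aldehyde may bind the chromium Lewis acid weakly and cycloadd slowly, so that diene hydrolysis or isomerisation wins and conversion or enantioselectivity falls short. The fallback is an aldol/oxa-Michael construction of the same ring; it sets out from 5 (with 1) and returns at 7. Base-mediated condensation of 5 with acetone (NaOH, aqueous acetone) would give (E)-4-[4-(benzyloxy)-3-methoxyphenyl]but-3-en-2-one F1. Its boron enolate (Ipc2BCl of the antipode that delivers the 5S carbinol, Et3N, Et2O, −78 °C) would add to octanal 1 to give (1E,5S)-1-[4-(benzyloxy)-3-methoxyphenyl]-5-hydroxydodec-1-en-3-one F2. Acid-mediated 6-endo oxa-Michael cyclisation (Amberlyst-15, CH2Cl2, rt) under thermodynamic control would then close the 2,6-cis ring of 7. In this variant the heptyl carbinol is set by the aldol and the sacrificial benzylic centre by equilibration.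

2. Step 5. The phenol benzyl ether should cleave quickly, but hydrogenolysis of the ring C–O bond may stall, and forcing it may begin to saturate the arene. The fallback replaces the metal-surface cleavage with an ionic reduction; it sets out from 8 and returns at 11, bypassing step 6. Et3SiH with BF3·OEt2 (CH2Cl2, −40 to 0 °C) would ionise the ring C2–O bond, helped by the para-benzyloxy donor, and reduce the benzylic cation to (3R,5S)-1-[4-(benzyloxy)-3-methoxyphenyl]dodecane-3,5-diol F3. Acetylation (Ac2O, pyridine, DMAP) would give (3R,5S)-1-[4-(benzyloxy)-3-methoxyphenyl]dodecane-3,5-diyl diacetate F4. Simple benzyl ether hydrogenolysis (H2, 1 bar, Pd/C, EtOAc) would then release 11.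

3. Step 6. The aminolysis may not be fully chemoselective, with partial loss of an aliphatic acetate on long exposure or incomplete cleavage of the hindered guaiacyl acetate. The fallback masks the phenol before acylation; it sets out from 9 and returns at 11. Phenoxide-selective O-alkylation (allyl bromide, K2CO3, acetone) would give (3R,5S)-1-[4-(allyloxy)-3-methoxyphenyl]dodecane-3,5-diol F5. Acetylation (Ac2O, pyridine, DMAP) would give (3R,5S)-1-[4-(allyloxy)-3-methoxyphenyl]dodecane-3,5-diyl diacetate F6. Allyl transfer to morpholine with Pd(PPh3)4 (zerovalent palladium, THF, rt) would then free the phenol of 11 with both acetates intact.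

**Further compounds**

F1 | step 3 | (E)-4-[4-(benzyloxy)-3-methoxyphenyl]but-3-en-2-one | CC(=O)/C=C/c1ccc(OCc2ccccc2)c(OC)c1
F2 | step 3 | (1E,5S)-1-[4-(benzyloxy)-3-methoxyphenyl]-5-hydroxydodec-1-en-3-one | CCCCCCC[C@H](O)CC(=O)/C=C/c1ccc(OCc2ccccc2)c(OC)c1
F3 | step 5 | (3R,5S)-1-[4-(benzyloxy)-3-methoxyphenyl]dodecane-3,5-diol | CCCCCCC[C@@H](C[C@@H](CCc1ccc(OCc2ccccc2)c(OC)c1)O)O
F4 | step 5 | (3R,5S)-1-[4-(benzyloxy)-3-methoxyphenyl]dodecane-3,5-diyl diacetate | CCCCCCC[C@@H](C[C@@H](CCc1ccc(OCc2ccccc2)c(OC)c1)OC(C)=O)OC(C)=O
F5 | step 6 | (3R,5S)-1-[4-(allyloxy)-3-methoxyphenyl]dodecane-3,5-diol | CCCCCCC[C@@H](C[C@@H](CCc1ccc(OCC=C)c(OC)c1)O)O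
F6 | step 6 | (3R,5S)-1-[4-(allyloxy)-3-methoxyphenyl]dodecane-3,5-diyl diacetate | CCCCCCC[C@@H](C[C@@H](CCc1ccc(OCC=C)c(OC)c1)OC(C)=O)OC(C)=O
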